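## The problem

Locants used throughout: each half is numbered O1–C2(CH3)2–C3–C4–C5–C6–C7 around the oxepane, C6–C7–C8–C9–C10–C11 around ring B, and C12 for the linker carbon on C11; the diacetate half is primed.

- The target consists of two oxepane–cyclohexane bicycles, each trans-fused through C6–C7, joined by the C12–C12′ bond between C11 and C11′.
- The two halves have the same configuration at C3, C6, C7 and C11. They differ only at C10 (exocyclic methylene versus methyl/acetoxy carbinol) and in acylation (free C3 hydroxyl versus C3′ acetate). One bicyclic intermediate can therefore serve both, provided the left C3 oxygen stays distinguishable to the end.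
- The quaternary C6 with its axial methyl group is the anchor of each half. From it can be derived C7 (axial hydrogen delivery anti to the methyl), C11 (equatorial C12, the thermodynamic position next to a C10 carbonyl) and C10′ (equatorial attack on a ketone whose axial face is blocked by the syn-axial methyl). C3 lies across the ring oxygen and needs reagent control.
- Fragile features are the exocyclic alkene (it would not survive a hydrogenation), the tertiary acetate (1,3-diaxial to the C6′ methyl, prone to elimination and acyl transfer), the β-oxygenated C10 ketone and C12 aldehyde of intermediates, and the C12–C12′ bond, which joins two carbons each flanked by a quaternary centre.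
- The feature that opens a photochemical entry: O1–C2(CH3)2–C3(O)–C4 is a 2,2-dimethylfuran-3(2H)-one ring into whose C4–C7 bond C5 and C6 have been inserted, and C6–C7 is also a ring B bond. A [2+2] addition of the furanone C4=C7 bond to a C6=C5 alkene, followed by scission of C4–C7, gives oxepane and ring B together.

## Retrosynthesis

**Methylene and linker.** Target 34 is traced through silyl ether 33 to ketone 32, because the exocyclic alkene cannot coexist with the hydrogenation that saturates the linker. Ketone 32 comes from alcohol 31 and this from alkene 30 and its precursor 29. Cutting C12=C12′ in 29 gives tetrazolyl sulfone 20 and aldehyde 27. An olefination is preferred over alkylation of a β-branched primary halide, which would be very slow. The diacetate half is made the aldehyde and carries its tertiary hydroxyl as a silyl ether, so that no acetate sits next to either reacting centre during the union. The tertiary acetate is added at 29, where the left half is still fully protected. The forward reaction must join two hindered carbons and then acylate a hindered tertiary alcohol selectively.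

**Two halves from one alcohol.** Sulfone 20 and aldehyde 27 are both traced to alcohol 16, which carries a benzylidene acetal across O10 and O12. Opening this acetal towards the secondary benzyl ether gives 18 and then 20 (C10 masked, C12 activated). Opening it towards the primary benzyl ether gives 22, whose oxidation to ketone 23 and methyl addition give carbinol 24 and then 27. A single protecting group thus supplies both differentiation patterns. The C3 oxygen is silylated in the left series (17) and acetylated in the right (21). The forward steps need the two opposite regiochemistries of reductive acetal opening and equatorial methyl delivery to 23.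

**Oxepane from cyclobutane.** Alcohol 16 comes from oxepan-3-one 15 by reagent-controlled reduction, and 15 from photoadduct 14 by re-forming the C4–C7 bond. In the forward sense this bond is the one to break: it is strained, carries the ring oxygen as donor on C7, and lies next to the C3 carbonyl through C4. Its scission turns the five-membered ring into the seven-membered one, whereas breaking C4–C5 would give a primary radical. The step must deliver hydrogen to C7 trans to the C6 methyl.

**The key cut.** Photoadduct 14 is opened at C6–C7 and C4–C5 to furanone 13. This removes ring B, the cyclobutane and three stereocentres at once and leaves a monocyclic chromophore on a six-membered acetal with two stereocentres. Cationic or aldol closures of C6–C7 alone would leave the quaternary centre and the seven-membered ether as separate problems. The forward reaction must close in the straight sense and on one alkene face.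

**Furanone.** Furanone 13 is cut at O1–C7 and C3–C4 to ynone acetate 11, and this to alkyne 9 and acid chloride 10. The acid chloride 10 brings C2, both methyl groups, C3 and O1 in one piece, and the cyclisation is base-mediated, which the acetal tolerates.

**Tether and stereocentres.** Acetal 9 comes from anti-diol 8, and 8 from epoxy alcohol 6 by opening at C11 with Grignard reagent 7 (C11–C6 bond). Epoxide 6 comes from allylic alcohol 5, ester 4, and finally pent-4-yn-1-ol 1 and ylide 2. A C10 ketal with a separate C12 ether was set aside for two reasons. It would have to be made from a β,γ-unsaturated β′-alkoxy ketone whose C11 centre racemises. Its axial oxygen would also lie 1,3 to the methyl group in the wanted transition state. The epoxide route gives C10 and C11 from one catalytic step and an equatorial O10 in a trans-fused dioxane.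

## Roads not taken

**Alternative 1:** The cut is at O1–C2 and C6–C11. In the forward step Me3SiOTf activates the terminal epoxide of diepoxy allylsilane A1; the inner epoxide oxygen attacks C2, and the allylsilane opens the resulting epoxonium ion at C6, giving bicycle A2.
- Merits: C3, C6, C7 and C11 come from two reagent-controlled epoxidations and an alkene geometry. The oxepane, ring B and the exocyclic alkene appear in one step, and the route to the bicycle is several steps shorter than the one chosen here.
- Weak points: the first epoxide can be opened in the tetrahydropyran-forming sense. The cation can also rearrange or eliminate before the allylsilane arrives. The exocyclic alkene that the cascade delivers cannot be carried through an olefination/hydrogenation union, so both halves would still pass through the C10 ketone.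
- Comparison: in step count and in the security of absolute configuration this road is better. The chosen plan sets against it that each ring-forming bond is made in a step whose regiochemistry is enforced (tether length, strain-driven scission) rather than by the partitioning of a cation, and that C10 emerges at the protected-alcohol level that both halves need.

**Alternative 2:** The cut is at C6–C11 only. Lactone A3 is converted (LDA, Me3SiCl) into its silyl ketene acetal, which rearranges through a boat transition state with ring contraction to cyclohexene acid A4.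
- Merits: the [3,3] shift is stereospecific. It sets the C6/C11 pair, the relationship that the photocycloaddition must obtain by face selection, by chirality transfer from one carbinol centre. C12 arrives as a carboxyl group and C10 as a ketal.
- Weak points: only ring B is made. The oxepane must then be built from the homoprenyl chain and the C7=C8 alkene, which requires oxygen on C7 cis to the methyl group and a seven-membered etherification at the tertiary C2 in competition with six-membered closure. The fully substituted alkene terminus puts one substituent inside the boat (allylic 1,3-strain), so the rearrangement is likely to be slow.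
- Comparison: for C6/C11 control A4 is superior to 14. The chosen plan sets against it that O1, C2, the C3 oxygen and the whole seven-membered ring arrive in the same two steps as ring B.

**Alternative 3:** The cut is at C6–C7 and C10–C11. Geranoyl imide A5, activated by Me2AlCl, adds across the 2- and 5-positions of 2-methylfuran A6 to give oxanorbornene A7.
- Merits: both ring B bonds form in one step with auxiliary control of absolute configuration. The C10 methyl group and an oxygen on C10 or C7 are in place, which suits the diacetate half.
- Weak points: furan is a reluctant and reversible diene, and a β,β-disubstituted acyl imide is a poor dienophile. The Lewis acid favours conjugate (Friedel–Crafts) addition of the furan or ring opening of the adduct. Regiochemistry and endo/exo selectivity must both be right. The bridge ether supplies only one of the two oxygens needed, and the oxepane remains to be built.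
- Comparison: absolute control by an auxiliary is more predictable in principle than the substrate control used here. The chosen plan sets against it a cycloaddition of documented type and the direct delivery of the oxepanone.

Key step: step 8

## Route

Remark on the chemistry: the alkene formed in step 22 is drawn E; its geometry is immaterial because it is hydrogenated in step 24.

Step 1
Reactants: 1 pent-4-yn-1-ol; 2 ethyl (triphenylphosphoranylidene)acetate
Product: 4 ethyl (2E)-hept-2-en-6-ynoate, via pent-4-ynal 3 (not isolated)
Conditions: IBX, DMSO, rt, 2 present from the start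
Reagents that add atoms: none
Why: Tandem IBX oxidation–Wittig olefination; the stabilised ylide traps the volatile aldehyde as it forms and gives the E-enoate.

Step 2
Reactants: 4 ethyl (2E)-hept-2-en-6-ynoate
Product: 5 (2E)-hept-2-en-6-yn-1-ol
Conditions: iBu2AlH, CH2Cl2, −78 °C; KNaC4H4O6 (aq) work-up
Reagents that add atoms: none
Why: 1,2-Reduction of the enoate by the aluminium hydride at low temperature; the terminal alkyne is not touched.

Step 3
Reactants: 5 (2E)-hept-2-en-6-yn-1-ol
Product: 6 [(2R,3R)-3-(but-3-yn-1-yl)oxiran-2-yl]methanol
Conditions: Ti(OiPr)4 (10 mol %), D-(−)-diethyl tartrate (12 mol %), t-BuOOH, 4 Å MS, CH2Cl2, −20 °C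
Reagents that add atoms: tert-butyl hydroperoxide, CC(C)(C)OO
Why: Sharpless asymmetric epoxidation; the D-tartrate ligand directs oxygen to the face that gives the (2R,3R)-epoxide, which fixes C10 and, after inversion in step 4, C11.

Step 4
Reactants: 6 [(2R,3R)-3-(but-3-yn-1-yl)oxiran-2-yl]methanol; 7 isopropenylmagnesium bromide, CH2=C(CH3)MgBr
Product: 8 (2S,3R)-2-(prop-1-en-2-yl)hept-6-yne-1,3-diol
Conditions: 7 (4 equiv), CuI (20 mol %), THF, −30 → 0 °C; NH4Cl (aq); NaIO4 wash
Reagents that add atoms: none
Why: Copper-catalysed anti SN2 opening of the 2,3-epoxy alcohol at the carbon next to CH2OH sets C11 by inversion and gives the anti-1,3-diol. The alkyne is carried as its magnesium acetylide, and the minor 1,2-diol from attack at C10 is cleaved by NaIO4.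

Step 5
Reactants: 8 (2S,3R)-2-(prop-1-en-2-yl)hept-6-yne-1,3-diol
Product: 9 (2S,4R,5S)-4-(but-3-yn-1-yl)-2-phenyl-5-(prop-1-en-2-yl)-1,3-dioxane
Conditions: PhCH(OMe)2, camphorsulfonic acid (cat.), CH2Cl2, rt
Reagents that add atoms: benzaldehyde dimethyl acetal, COC(OC)c1ccccc1
Why: Acid-catalysed transacetalisation under thermodynamic control gives the chair dioxane with phenyl, C9 chain and isopropenyl all equatorial, so the acetal centre is set by the ring.

Step 6
Reactants: 9 (2S,4R,5S)-4-(but-3-yn-1-yl)-2-phenyl-5-(prop-1-en-2-yl)-1,3-dioxane; 10 2-acetoxy-2-methylpropanoyl chloride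
Product: 11 2-methyl-3-oxo-7-[(2S,4R,5S)-2-phenyl-5-(prop-1-en-2-yl)-1,3-dioxan-4-yl]hept-4-yn-2-yl acetate
Conditions: PdCl2(PPh3)2 (2 mol %), CuI (4 mol %), Et3N, THF, rt
Reagents that add atoms: none
Why: Acyl Sonogashira coupling of the terminal alkyne with an acid chloride that has no α-hydrogen (no ketene pathway) gives the ynone; acetal and alkene are inert.

Step 7
Reactants: 11 ynone acetate
Product: 13 2,2-dimethyl-5-{2-[(2S,4R,5S)-2-phenyl-5-(prop-1-en-2-yl)-1,3-dioxan-4-yl]ethyl}furan-3(2H)-one, via hydroxy ynone 12 (not isolated)
Conditions: K2CO3, MeOH, 0 °C → rt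
Reagents that add atoms: none
Why: Methanolysis of the activated α′-acetate is followed by base-mediated 5-endo-dig oxa-Michael cyclisation of the α′-hydroxy ynone (directly or through its β-methoxy enone), the known route to 3(2H)-furanones.

Step 8
Reactants: 13 furanone
Product: 14 cyclobutane photoadduct (bonds C6–C7 and C4–C5 formed; 4S,6R,7S,10R,11S; methyl on C6 cis to C12)
Conditions: hν (350 nm, Pyrex), degassed CH2Cl2, 5 mM, 0 °C
Reagents that add atoms: none
Why: Excitation of the β-alkoxy enone and intersystem crossing give its triplet, which adds stepwise to the tethered 1,1-disubstituted alkene: C7 bonds to C6, and the resulting 1,4-biradical (C4/C5) closes C4–C5 after spin inversion. The closest known reaction type is the intramolecular [2+2] photocycloaddition of 5-(ω-alkenyl)-3(2H)-furanones and of dioxinones, which gives straight adducts when four atoms separate chromophore and alkene. Ring B closes in the 1,6-mode (six-membered, exo with respect to the alkene) through a chair in which the trans-fused dioxane holds C9 and C6 gauche and keeps C12 and O10 equatorial; the cyclobutane then closes by combination of the C4 and C5 radical centres and is cis-fused both to ring B and to the five-membered ring. C6 is controlled by C10 and C11 through this chair: the methyl group is expected in the pseudo-axial site, where it meets only axial hydrogens on C8 and C10 and stays clear of the gem-dimethyl group on C2, while the methylene terminus lies under C4, and this places the methyl cis to C12. C7 follows from C6 because only a cis-fused four-membered ring can close, and C4 follows from C7 because the five-membered ring must be cis-fused to the cyclobutane; both are transient, since C4 becomes CH2 and C7 is reset in step 9. The step needs straight rather than crossed (C7–C5, C4–C6) regiochemistry, which the six- over seven-membered first closure and the gauche pre-organisation by the acetal should secure. It also needs attack on one alkene face, for which the locked equatorial C12 and the equatorial (not axial) oxygen at C10 are relied on. Dilute long-wavelength irradiation stopped at full conversion limits secondary α-cleavage of the product ketone.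

Step 9
Reactants: 14 cyclobutane photoadduct
Product: 15 trans-fused oxepan-3-one (6R,7R,10R,11S; O10,O12-benzylidene acetal retained)
Conditions: SmI2 (2.5 equiv), THF–MeOH (10:1), −78 °C
Reagents that add atoms: none
Why: Ketyl formation at C3 and β-scission of the strained C4–C7 bond give a samarium enolate and a tertiary α-oxygenated radical at C7, the known reductive fragmentation of cyclobutyl ketones from photoadducts. The C7 radical (or its organosamarium) should take up hydrogen axially, anti to the axial C6 methyl, which gives the trans ring fusion.

Step 10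
Reactants: 15 oxepan-3-one
Product: 16 (3R)-oxepan-3-ol
Conditions: (S)-2-methyl-CBS-oxazaborolidine (20 mol %), BH3·SMe2, THF, −20 °C
Reagents that add atoms: none
Why: Corey–Bakshi–Shibata reduction; the quaternary C2 side acts as the large group and C4H2 as the small one, so the (S)-catalyst gives the (3R)-alcohol under reagent control.

Step 11
Reactants: 16 (3R)-oxepan-3-ol
Product: 17 C3 tert-butyldimethylsilyl ether of 16
Conditions: TBSOTf, 2,6-lutidine, CH2Cl2, 0 °C
Reagents that add atoms: tert-butyldimethylsilyl trifluoromethanesulfonate, CC(C)(C)[Si](C)(C)OS(=O)(=O)C(F)(F)F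
Why: Silylation of the hindered secondary alcohol with the silyl triflate; this group marks the left C3 oxygen until the last step.

Step 12
Reactants: 17 silyl ether
Product: 18 left-half primary alcohol (C10 benzyl ether, C12 hydroxyl, C3 silyl ether)
Conditions: iBu2AlH, toluene, 0 °C → rt
Reagents that add atoms: none
Why: Reductive opening of the benzylidene acetal: aluminium binds the less hindered primary oxygen, so the benzyl group ends on O10 and the primary alcohol is freed, as with 4,6-O-benzylidene hexopyranosides.

Step 13
Reactants: 18 left-half primary alcohol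
Product: 19 C12 (1-phenyl-1H-tetrazol-5-yl) sulfide
Conditions: 1-phenyl-1H-tetrazole-5-thiol, PPh3, diisopropyl azodicarboxylate, THF, 0 °C → rt
Reagents that add atoms: 1-phenyl-1H-tetrazole-5-thiol, Sc1nnnn1-c1ccccc1
Why: Mitsunobu thioetherification of the primary alcohol; the secondary silyl and benzyl ethers do not take part.

Step 14
Reactants: 19 tetrazolyl sulfide
Product: 20 left-half sulfone (C12 1-phenyl-1H-tetrazol-5-ylsulfonyl, C10 benzyl ether, C3 silyl ether)
Conditions: (NH4)6Mo7O24·4H2O (cat.), H2O2 (30 %), EtOH, 0 °C → rt
Reagents that add atoms: hydrogen peroxide, OO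
Why: Molybdate-catalysed oxidation of the sulfide to the sulfone, the standard preparation of Julia–Kocienski reagents.

Step 15
Reactants: 16 (3R)-oxepan-3-ol
Product: 21 C3 acetate of 16
Conditions: Ac2O, pyridine, 4-(dimethylamino)pyridine (cat.), CH2Cl2, rt
Reagents that add atoms: acetic anhydride, CC(=O)OC(C)=O
Why: Acetylation installs the final C3′ ester, which also protects this oxygen during the oxidation at C10.

Step 16
Reactants: 21 acetate
Product: 22 right-half secondary alcohol (C12 benzyl ether, C10 hydroxyl equatorial, C3 acetate)
Conditions: Et3SiH, TfOH, 4 Å MS, CH2Cl2, −78 °C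
Reagents that add atoms: none
Why: Acid-promoted reductive opening of the benzylidene acetal with the opposite regiochemistry (primary benzyl ether, free secondary hydroxyl), as with 4,6-O-benzylidene hexopyranosides under silane/strong acid.

Step 17
Reactants: 22 secondary alcohol
Product: 23 C10 ketone (C12 benzyl ether, C3 acetate)
Conditions: Dess–Martin periodinane, NaHCO3, CH2Cl2, rt
Reagents that add atoms: none
Why: Buffered hypervalent-iodine oxidation; C11 already has the thermodynamically preferred equatorial C12, and the neutral medium avoids β-elimination of the benzyloxy group.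

Step 18
Reactants: 23 C10 ketone
Product: 24 (10S)-tertiary alcohol (methyl equatorial, hydroxyl axial)
Conditions: MeMgBr, CeCl3 (anhydrous), THF, −78 °C
Reagents that add atoms: methylmagnesium bromide, C[Mg]Br
Why: Organocerium addition to the ketone; the axial trajectory is blocked by the syn-axial C6 methyl, so the methyl group enters equatorially and the hydroxyl becomes axial. The weakly basic reagent avoids enolisation with loss of benzyloxide and spares the hindered acetate at this temperature.

Step 19
Reactants: 24 tertiary alcohol
Product: 25 C10 trimethylsilyl ether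
Conditions: Me3SiOTf, 2,6-lutidine, CH2Cl2, −78 → 0 °C
Reagents that add atoms: trimethylsilyl trifluoromethanesulfonate, C[Si](C)(C)OS(=O)(=O)C(F)(F)F
Why: Silylation of the tertiary alcohol with the silyl triflate masks it during the olefination, where a free β-hydroxy aldehyde could undergo retro-aldol cleavage.

Step 20
Reactants: 25 trimethylsilyl ether
Product: 26 right-half primary alcohol (C12 hydroxyl)
Conditions: H2 (1 atm), Pd/C, EtOAc, rt
Reagents that add atoms: none
Why: Hydrogenolysis of the benzyl ether under neutral conditions; acetate and silyl ether remain.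

Step 21
Reactants: 26 primary alcohol
Product: 27 right-half aldehyde (C12 formyl, C10 trimethylsilyl ether, C3 acetate)
Conditions: Dess–Martin periodinane, NaHCO3, CH2Cl2, 0 °C → rt
Reagents that add atoms: none
Why: Buffered oxidation to the β-silyloxy aldehyde, which is used without delay; the equatorial formyl group is the stable configuration at C11.

Step 22
Reactants: 20 left-half sulfone; 27 right-half aldehyde
Product: 29 C12=C12′ alkene with free C10′ tertiary alcohol, via trimethylsilyl ether 28 (not isolated)
Conditions: 20, KN(SiMe3)2, 1,2-dimethoxyethane, −78 °C; 27, −78 °C → rt; then citric acid, MeOH, rt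
Reagents that add atoms: none
Why: Julia–Kocienski olefination (addition, Smiles rearrangement, loss of SO2 and tetrazolone) forms the linker double bond without an acetate near either reacting carbon. The mild acidic methanolysis then removes only the tertiary trimethylsilyl ether.

Step 23
Reactants: 29 alkene tertiary alcohol
Product: 30 alkene with C3′ and C10′ acetates
Conditions: Ac2O, 4-(dimethylamino)pyridine, Et3N, toluene, 60 °C
Reagents that add atoms: acetic anhydride, CC(=O)OC(C)=O
Why: Nucleophile-catalysed acylation of the tertiary alcohol; every other oxygen is protected (silyl ether, benzyl ether, acetate), so only C10′–OH can react.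

Step 24
Reactants: 30 alkene diacetate
Product: 31 saturated C10 secondary alcohol
Conditions: H2 (4 atm), Pd(OH)2/C, EtOAc–EtOH, rt
Reagents that add atoms: none
Why: Hydrogenation of the disubstituted alkene and hydrogenolysis of the C10 benzyl ether in one operation; no stereocentre is created.

Step 25
Reactants: 31 secondary alcohol
Product: 32 C10 ketone of the coupled system
Conditions: Dess–Martin periodinane, NaHCO3, CH2Cl2, rt
Reagents that add atoms: none
Why: Oxidation of the only free hydroxyl; C11 keeps its equatorial substituent, which is also the thermodynamic arrangement.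

Step 26
Reactants: 32 C10 ketone
Product: 33 exocyclic methylene compound (C3 silyl ether)
Conditions: Zn, CH2Br2, TiCl4, THF (reagent formed at 0 °C); 32, CH2Cl2, rt
Reagents that add atoms: dibromomethane, BrCBr
Why: Lombardo methylenation; the non-basic titanium–zinc reagent converts hindered, enolisable ketones without epimerising C11 and does not attack the acetates.

Step 27
Reactants: 33 silyl ether
Product: 34 target compound
Conditions: HF·pyridine, pyridine, THF, 0 °C → rt
Reagents that add atoms: none
Why: Buffered fluoride cleavage of the tert-butyldimethylsilyl ether frees the left C3 hydroxyl without acyl migration or isomerisation of the exocyclic alkene.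

## Compound list

1 | pent-4-yn-1-ol | OCCCC#C | starting material
2 | ethyl (triphenylphosphoranylidene)acetate | CCOC(=O)C=P(c1ccccc1)(c1ccccc1)c1ccccc1 | starting material
3 | pent-4-ynal | O=CCCC#C | intermediate
4 | ethyl (2E)-hept-2-en-6-ynoate | CCOC(=O)/C=C/CCC#C | intermediate
5 | (2E)-hept-2-en-6-yn-1-ol | OC/C=C/CCC#C | intermediate
6 | [(2R,3R)-3-(but-3-yn-1-yl)oxiran-2-yl]methanol | OC[C@H]1O[C@@H]1CCC#C | intermediate
7 | isopropenylmagnesium bromide, CH2=C(CH3)MgBr | CC(=C)[Mg]Br | starting material
8 | (2S,3R)-2-(prop-1-en-2-yl)hept-6-yne-1,3-diol (C11 S, C10 R, anti) | OC[C@H](C(C)=C)[C@H](O)CCC#C | intermediate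
9 | (2S,4R,5S)-4-(but-3-yn-1-yl)-2-phenyl-5-(prop-1-en-2-yl)-1,3-dioxane (all substituents equatorial) | C#CCC[C@H]1O[C@@H](c2ccccc2)OC[C@@H]1C(C)=C | intermediate
10 | 2-acetoxy-2-methylpropanoyl chloride | CC(=O)OC(C)(C)C(Cl)=O | starting material
11 | 2-methyl-3-oxo-7-[(2S,4R,5S)-2-phenyl-5-(prop-1-en-2-yl)-1,3-dioxan-4-yl]hept-4-yn-2-yl acetate | CC(=O)OC(C)(C)C(=O)C#CCC[C@H]1O[C@@H](c2ccccc2)OC[C@@H]1C(C)=C | intermediate
12 | 2-hydroxy-2-methyl-7-[(2S,4R,5S)-2-phenyl-5-(prop-1-en-2-yl)-1,3-dioxan-4-yl]hept-4-yn-3-one | CC(C)(O)C(=O)C#CCC[C@H]1O[C@@H](c2ccccc2)OC[C@@H]1C(C)=C | intermediate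
13 | 2,2-dimethyl-5-{2-[(2S,4R,5S)-2-phenyl-5-(prop-1-en-2-yl)-1,3-dioxan-4-yl]ethyl}furan-3(2H)-one | CC1(C)OC(CC[C@H]2O[C@@H](c3ccccc3)OC[C@@H]2C(C)=C)=CC1=O | intermediate
14 | photoadduct: cyclobutane C4–C5–C6–C7 cis-fused to the 2,2-dimethyltetrahydrofuran-3-one (O1, C2, C3, C4, C7) and to ring B, trans-fused (S)-2-phenyl-1,3-dioxane over O10/C10/C11/C12/O12; 4S,6R,7S,10R,11S | O=C1[C@H]2C[C@]3(C)[C@H]4CO[C@H](c5ccccc5)O[C@@H]4CC[C@]23OC1(C)C | intermediate
15 | oxepan-3-one: 2,2,6-trimethyl oxepanone trans-fused at C6–C7 to ring B, O10,O12-benzylidene acetal; 6R,7R,10R,11S | O=C1CC[C@]2(C)[C@H]3CO[C@H](c4ccccc4)O[C@@H]3CC[C@H]2OC1(C)C | intermediate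
16 | (3R)-alcohol of 15 | O[C@@H]1CC[C@]2(C)[C@H]3CO[C@H](c4ccccc4)O[C@@H]3CC[C@H]2OC1(C)C | intermediate
17 | C3 tert-butyldimethylsilyl ether of 16 | CC(C)(C)[Si](C)(C)O[C@@H]1CC[C@]2(C)[C@H]3CO[C@H](c4ccccc4)O[C@@H]3CC[C@H]2OC1(C)C | intermediate
18 | left-half alcohol: C3 silyl ether, C10 benzyl ether (equatorial), C12 hydroxyl | CC(C)(C)[Si](C)(C)O[C@@H]1CC[C@]2(C)[C@@H](CO)[C@H](OCc3ccccc3)CC[C@H]2OC1(C)C | intermediate
19 | left-half C12 (1-phenyl-1H-tetrazol-5-yl) sulfide | CC(C)(C)[Si](C)(C)O[C@@H]1CC[C@]2(C)[C@@H](CSc3nnnn3-c4ccccc4)[C@H](OCc5ccccc5)CC[C@H]2OC1(C)C | intermediate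
20 | left-half C12 (1-phenyl-1H-tetrazol-5-yl) sulfone | CC(C)(C)[Si](C)(C)O[C@@H]1CC[C@]2(C)[C@@H](CS(=O)(=O)c3nnnn3-c4ccccc4)[C@H](OCc5ccccc5)CC[C@H]2OC1(C)C | intermediate
21 | C3 acetate of 16 | CC(=O)O[C@@H]1CC[C@]2(C)[C@H]3CO[C@H](c4ccccc4)O[C@@H]3CC[C@H]2OC1(C)C | intermediate
22 | right-half alcohol: C3 acetate, C12 benzyl ether, C10 hydroxyl (equatorial) | CC(=O)O[C@@H]1CC[C@]2(C)[C@@H](COCc3ccccc3)[C@H](O)CC[C@H]2OC1(C)C | intermediate
23 | right-half C10 ketone: C3 acetate, C12 benzyl ether | CC(=O)O[C@@H]1CC[C@]2(C)[C@@H](COCc3ccccc3)C(=O)CC[C@H]2OC1(C)C | intermediate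
24 | right-half (10S)-tertiary alcohol: C10 methyl equatorial, hydroxyl axial | CC(=O)O[C@@H]1CC[C@]2(C)[C@@H](COCc3ccccc3)[C@@](C)(O)CC[C@H]2OC1(C)C | intermediate
25 | C10 trimethylsilyl ether of 24 | CC(=O)O[C@@H]1CC[C@]2(C)[C@@H](COCc3ccccc3)[C@@](C)(O[Si](C)(C)C)CC[C@H]2OC1(C)C | intermediate
26 | right-half primary alcohol: C12 hydroxyl, C10 trimethylsilyl ether, C3 acetate | CC(=O)O[C@@H]1CC[C@]2(C)[C@@H](CO)[C@@](C)(O[Si](C)(C)C)CC[C@H]2OC1(C)C | intermediate
27 | right-half aldehyde: C12 formyl, C10 trimethylsilyl ether, C3 acetate | CC(=O)O[C@@H]1CC[C@]2(C)[C@@H](C=O)[C@@](C)(O[Si](C)(C)C)CC[C@H]2OC1(C)C | intermediate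
28 | coupled (E)-C12=C12′ alkene: left C3 silyl ether and C10 benzyl ether, right C3′ acetate and C10′ trimethylsilyl ether | CC(C)(C)[Si](C)(C)O[C@@H]1CC[C@]2(C)[C@@H](/C=C/[C@H]4[C@@](C)(O[Si](C)(C)C)CC[C@H]5OC(C)(C)[C@H](OC(C)=O)CC[C@]45C)[C@H](OCc3ccccc3)CC[C@H]2OC1(C)C | intermediate
29 | coupled alkene with free C10′ tertiary alcohol | CC(C)(C)[Si](C)(C)O[C@@H]1CC[C@]2(C)[C@@H](/C=C/[C@H]4[C@@](C)(O)CC[C@H]5OC(C)(C)[C@H](OC(C)=O)CC[C@]45C)[C@H](OCc3ccccc3)CC[C@H]2OC1(C)C | intermediate
30 | coupled alkene with C3′ and C10′ acetates | CC(C)(C)[Si](C)(C)O[C@@H]1CC[C@]2(C)[C@@H](/C=C/[C@H]4[C@@](C)(OC(C)=O)CC[C@H]5OC(C)(C)[C@H](OC(C)=O)CC[C@]45C)[C@H](OCc3ccccc3)CC[C@H]2OC1(C)C | intermediate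
31 | saturated diacetate with free C10 hydroxyl, C3 silyl ether | CC(C)(C)[Si](C)(C)O[C@@H]1CC[C@]2(C)[C@@H](CC[C@H]4[C@@](C)(OC(C)=O)CC[C@H]5OC(C)(C)[C@H](OC(C)=O)CC[C@]45C)[C@H](O)CC[C@H]2OC1(C)C | intermediate
32 | C10 ketone of the coupled diacetate, C3 silyl ether | CC(C)(C)[Si](C)(C)O[C@@H]1CC[C@]2(C)[C@@H](CC[C@H]4[C@@](C)(OC(C)=O)CC[C@H]5OC(C)(C)[C@H](OC(C)=O)CC[C@]45C)C(=O)CC[C@H]2OC1(C)C | intermediate
33 | C3 tert-butyldimethylsilyl ether of the target | CC(C)(C)[Si](C)(C)O[C@@H]1CC[C@]2(C)[C@@H](CC[C@H]4[C@@](C)(OC(C)=O)CC[C@H]5OC(C)(C)[C@H](OC(C)=O)CC[C@]45C)C(=C)CC[C@H]2OC1(C)C | intermediate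
34 | CNP0412606.2 (left half 3R,6R,7R,11S with C10 methylene; right half 3′R,6′R,7′R,10′S,11′R diacetate) | O[C@@H]1CC[C@]2(C)[C@@H](CC[C@H]4[C@@](C)(OC(C)=O)CC[C@H]5OC(C)(C)[C@H](OC(C)=O)CC[C@]45C)C(=C)CC[C@H]2OC1(C)C | target

## Step count and uncertain steps

Total: 27 steps. Longest linear sequence: 23 steps (steps 1–10, 15–21, 22–27); the left branch (steps 11–14) is four steps from 16.

**Step 8 (key step).** The most likely failure is attack on the other face of the alkene: the rotamer about C11–C6 with the methylene terminus, not the methyl group, in the pseudo-axial site would give the adduct epimeric at C4, C6 and C7. The two rotamers differ only in whether methyl or methylene lies next to C10 and under the furanone, so the preference may be small or reversed. Crossed 1,7-closure is a second possibility.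

**Step 9.** The most likely failure is hydrogen uptake at C7 from the equatorial side (cis-fused oxepane), or loss of the C7 radical by disproportionation to an enol ether, because this centre is rebuilt from a planar radical whose reduction by divalent samarium is slow.

Fallback: a polar instead of a radical opening. It sets out from 14. BF3·OEt2 and Et3SiH in CH2Cl2 at −78 °C open the donor–acceptor cyclobutane (ring oxygen on C7, C3 ketone beside C4) heterolytically to the C7 oxocarbenium ion and a boron enolate. Hydride then adds to the oxocarbenium ion axially, and aqueous work-up returns 15. At this temperature the benzylidene acetal should not be reduced. The fallback makes no compound outside the list (F0).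

**Step 22.** The most likely failure is slow addition of the hindered sulfonyl anion to the α-branched aldehyde, so that enolisation of 27 and self-consumption of the metalated tetrazolyl sulfone compete; both reacting carbons are flanked by a quaternary centre.

Fallback: a stepwise Julia–Lythgoe union with a smaller, more nucleophilic sulfone.
- It sets out from 18. PhSSPh/Bu3P gives the phenyl sulfide F1, and (NH4)6Mo7O24/H2O2 gives the phenyl sulfone F2.
- n-BuLi at −78 °C, then 27, then Ac2O give the β-acetoxy sulfone F3 (mixture at the two new centres).
- SmI2 in THF–N,N′-dimethylpropyleneurea effects reductive elimination to 28, which citric acid in MeOH converts into 29, where the route is rejoined.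

**Step 23.** The most likely failure is incomplete acylation of the axial tertiary hydroxyl, which is 1,3-diaxial to the C6′ methyl, under conditions mild enough for the silyl ether.

Fallback: acetylate before the union, where no silyl ether restricts the choice of acylation conditions.
- It sets out from 24. Ac2O with catalytic Sc(OTf)3 in MeCN at −20 °C gives the diacetate benzyl ether F4.
- H2 over Pd/C gives the diacetate alcohol F5, and Dess–Martin oxidation the diacetate aldehyde F6.
- Olefination of F6 with 20 (KN(SiMe3)2 added to the mixture of both partners at −78 °C, to shorten the life of the anion beside the β-acetoxy aldehyde) gives 30 directly, where the route is rejoined.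

## Further compounds

F0 | step 9 | none | none
F1 | step 22 | left-half C12 phenyl sulfide (C3 silyl ether, C10 benzyl ether) | CC(C)(C)[Si](C)(C)O[C@@H]1CC[C@]2(C)[C@@H](CSc3ccccc3)[C@H](OCc4ccccc4)CC[C@H]2OC1(C)C
F2 | step 22 | left-half C12 phenyl sulfone | CC(C)(C)[Si](C)(C)O[C@@H]1CC[C@]2(C)[C@@H](CS(=O)(=O)c3ccccc3)[C@H](OCc4ccccc4)CC[C@H]2OC1(C)C
F3 | step 22 | β-acetoxy phenyl sulfone adduct of F2 and 27 (C12 phenylsulfonyl, C12′ acetoxy, both centres unassigned) | CC(C)(C)[Si](C)(C)O[C@@H]1CC[C@]2(C)[C@@H](C(C(OC(C)=O)[C@H]4[C@@](C)(O[Si](C)(C)C)CC[C@H]5OC(C)(C)[C@H](OC(C)=O)CC[C@]45C)S(=O)(=O)c3ccccc3)[C@H](OCc6ccccc6)CC[C@H]2OC1(C)C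
F4 | step 23 | right-half C3,C10-diacetate with C12 benzyl ether | CC(=O)O[C@@H]1CC[C@]2(C)[C@@H](COCc3ccccc3)[C@@](C)(OC(C)=O)CC[C@H]2OC1(C)C
F5 | step 23 | right-half C3,C10-diacetate with C12 hydroxyl | CC(=O)O[C@@H]1CC[C@]2(C)[C@@H](CO)[C@@](C)(OC(C)=O)CC[C@H]2OC1(C)C
F6 | step 23 | right-half C3,C10-diacetate C12 aldehyde | CC(=O)O[C@@H]1CC[C@]2(C)[C@@H](C=O)[C@@](C)(OC(C)=O)CC[C@H]2OC1(C)C
A1 | alternative 1 | (Z)-allylsilane pivalate carrying the (3R)-2,3-epoxide and the (6R,7R)-6,7-epoxide | CC1(C)O[C@@H]1CC[C@@]2(C)O[C@@H]2CC/C(C[Si](C)(C)C)=C/COC(=O)C(C)(C)C
A2 | alternative 1 | exo-methylene oxepane–cyclohexane half with C3 hydroxyl and C12 pivalate | CC(C)(C)C(=O)OC[C@@H]1[C@@]2(C)CC[C@@H](O)C(C)(C)O[C@@H]2CCC1=C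
A3 | alternative 2 | (R)-6-[(1Z)-2,6-dimethylhepta-1,5-dien-1-yl] δ-lactone with C10 dioxolane | O=C1CC2(OCCO2)C[C@H](/C=C(C)\CCC=C(C)C)O1
A4 | alternative 2 | ring B cyclohexene acid with C12 carboxyl on C11, quaternary C6 and C10 dioxolane | OC(=O)[C@@H]1[C@@](C)(CCC=C(C)C)C=CCC12OCCO2
A5 | alternative 3 | (S)-4-benzyl-3-[(2E)-3,7-dimethylocta-2,6-dienoyl]oxazolidin-2-one | CC(C)=CCC/C(C)=C/C(=O)N1[C@@H](Cc2ccccc2)COC1=O
A6 | alternative 3 | 2-methylfuran | Cc1ccco1
A7 | alternative 3 | exo-acyl 7-oxanorbornene with C6 methyl and homoprenyl, C10 bridgehead methyl | O=C(N1[C@@H](Cc2ccccc2)COC1=O)[C@@H]3[C@@](C)(CCC=C(C)C)[C@H]4C=C[C@]3(C)O4
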